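**Retrosynthetic overview**

1. The target is taken back to its 5-O-MOM ether; the last step is a mild acetal cleavage.
2. Ring C is cut at two bonds on neighbouring ring-A carbons, O1–C8a and C4–C4a. An aryne of ring A (C4a≡C8a, from a 2-silylaryl triflate) takes up the alkoxide oxygen of an (S)-3-silyloxy Weinreb amide at C8a, and the aryl anion left at C4a closes ring C by attacking the amide carbon (bond C4–C4a).
3. Enabling feature: O1 and the C4 carbonyl sit on adjacent carbons C8a and C4a of ring A, and C5, next to C4a, carries oxygen. Ring A is therefore the adduct of a 3-oxy-benzyne whose oxygen steers the nucleophile to C8a and the carbanion to C4a.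
4. The aryne precursor comes from 5-methoxyresorcinol: geranyl by lithiation between OMOM and OMe, then carbamate-directed silylation and triflation. The amide comes from ethyl 3-(3,4-dimethoxyphenyl)-3-oxopropanoate by asymmetric transfer hydrogenation, which sets C2.
5. Order of ring formation: rings A and B are purchased aromatic; ring C is the only ring made, in the key step.

Key step: step 11

Remark: geranyl means (2E)-3,7-dimethylocta-2,6-dien-1-yl and flavanone numbering is used for rings A and C; the sense of the transfer hydrogenation in step 8 is assumed to follow the acetophenone model for this ligand.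

**Route**

Step 1
Reactants: 1 5-methoxybenzene-1,3-diol (5-methoxyresorcinol)
Product: 2 3-methoxy-5-{[tri(propan-2-yl)silyl]oxy}phenol
Conditions: TIPSCl (1 equiv), imidazole, DMF, 0 → 20 °C; chromatography, diol and bis-ether recycled
Reagents that add atoms: chlorotri(propan-2-yl)silane, CC(C)[Si](Cl)(C(C)C)C(C)C
Why: Statistical mono-O-silylation of the symmetric diol with one equivalent of a bulky chlorosilane should give the mono-ether, which is separable from diol and bis-ether.

Step 2
Reactants: 2 3-methoxy-5-{[tri(propan-2-yl)silyl]oxy}phenol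
Product: 3 [3-methoxy-5-(methoxymethoxy)phenoxy]tri(propan-2-yl)silane
Conditions: MOMCl, i-Pr2NEt, CH2Cl2, 0 → 20 °C
Reagents that add atoms: chloromethyl methyl ether, COCCl
Why: O-alkylation of the remaining phenol with MOMCl under amine base (acetal formation) leaves the silyl ether untouched.

Step 3
Reactants: 3 [3-methoxy-5-(methoxymethoxy)phenoxy]tri(propan-2-yl)silane and 4 geranyl bromide, (2E)-1-bromo-3,7-dimethylocta-2,6-diene
Product: 6 [4-geranyl-3-methoxy-5-(methoxymethoxy)phenoxy]tri(propan-2-yl)silane, via aryllithium 5 (not isolated)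
Conditions: n-BuLi, TMEDA, THF, 0 °C; CuBr·SMe2 (0.1 equiv), −78 °C; 4, −78 → 0 °C
Reagents that add atoms: none
Why: Directed ortho-metalation should occur between the MOM acetal and the methoxy group (both direct there, while the positions beside the bulky, non-coordinating OTIPS are shielded), and copper-catalysed allylic substitution on the primary carbon of geranyl bromide keeps the E geometry.

Step 4
Reactants: 6 [4-geranyl-3-methoxy-5-(methoxymethoxy)phenoxy]tri(propan-2-yl)silane
Product: 7 4-geranyl-3-methoxy-5-(methoxymethoxy)phenol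
Conditions: TBAF, AcOH (1.1 equiv each), THF, 0 °C
Reagents that add atoms: none
Why: Fluoride-mediated cleavage of the aryl silyl ether, buffered with acetic acid, should free the phenol without touching the acetal or the diene.

Step 5
Reactants: 7 4-geranyl-3-methoxy-5-(methoxymethoxy)phenol
Product: 8 4-geranyl-3-methoxy-5-(methoxymethoxy)phenyl N-(propan-2-yl)carbamate
Conditions: i-PrNCO, Et3N (0.2 equiv), CH2Cl2, 20 °C
Reagents that add atoms: isopropyl isocyanate, CC(C)N=C=O
Why: Base-catalysed addition of the phenol to the isocyanate (carbamoylation) installs a strong directing group that can later be removed under mild amine conditions.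

Step 6
Reactants: 8 4-geranyl-3-methoxy-5-(methoxymethoxy)phenyl N-(propan-2-yl)carbamate
Product: 12 4-geranyl-5-methoxy-3-(methoxymethoxy)-2-(trimethylsilyl)phenyl N-(propan-2-yl)carbamate, via N-silyl carbamate 9 (not isolated), via aryllithium 10 (not isolated), via N-silyl C-silyl carbamate 11 (not isolated)
Conditions: TMEDA, TMSOTf, Et2O, 0 → 20 °C; n-BuLi, TMEDA, −78 °C; TMSCl, −78 → 20 °C; aq. NH4Cl
Reagents that add atoms: chlorotrimethylsilane, C[Si](C)(C)Cl
Why: Directed ortho-metalation of the in situ N-silylated carbamate should take place at the ring carbon between the carbamate and the MOM acetal (the two strongest directing groups), since the other ortho position is flanked only by the methoxy group whose methyl is turned toward it by the geranyl chain; silyl quench and hydrolytic loss of the N-silyl group then give the C-silyl carbamate.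

Step 7
Reactants: 12 4-geranyl-5-methoxy-3-(methoxymethoxy)-2-(trimethylsilyl)phenyl N-(propan-2-yl)carbamate
Product: 14 4-geranyl-5-methoxy-3-(methoxymethoxy)-2-(trimethylsilyl)phenyl trifluoromethanesulfonate, via silyl phenol 13 (not isolated)
Conditions: Et2NH, DBU, MeCN, 40 °C; then PhNTf2, 20 °C
Reagents that add atoms: N-phenylbis(trifluoromethanesulfonimide), O=S(=O)(N(c1ccccc1)S(=O)(=O)C(F)(F)F)C(F)(F)F
Why: Amine-induced E1cB cleavage of the N–H carbamate (the isocyanate is trapped as a urea) unmasks the phenoxide, which is O-triflated in the same flask to give a Kobayashi-type aryne precursor.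

Step 8
Reactants: 15 ethyl 3-(3,4-dimethoxyphenyl)-3-oxopropanoate
Product: 16 ethyl (3S)-3-(3,4-dimethoxyphenyl)-3-hydroxypropanoate
Conditions: RuCl(p-cymene)[(S,S)-TsDPEN] (1 mol %), HCO2H/Et3N (5:2), DMF, 40 °C
Reagents that add atoms: none
Why: Noyori–Ikariya asymmetric transfer hydrogenation of the aryl ketone; the (S,S)-diamine ligand should deliver hydride to the face that gives the (S)-carbinol, which becomes C2 of the target.

Step 9
Reactants: 16 ethyl (3S)-3-(3,4-dimethoxyphenyl)-3-hydroxypropanoate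
Product: 17 (3S)-3-(3,4-dimethoxyphenyl)-3-hydroxy-N-methoxy-N-methylpropanamide
Conditions: MeNH(OMe)·HCl, i-PrMgCl, THF, −20 → 0 °C
Reagents that add atoms: N,O-dimethylhydroxylamine hydrochloride, CNOC.Cl
Why: Direct ester-to-Weinreb-amide aminolysis with the magnesium amide tolerates the free β-hydroxy group (as its magnesium alkoxide) and does not involve the stereocentre.

Step 10
Reactants: 17 (3S)-3-(3,4-dimethoxyphenyl)-3-hydroxy-N-methoxy-N-methylpropanamide
Product: 18 (3S)-3-(3,4-dimethoxyphenyl)-N-methoxy-N-methyl-3-[(trimethylsilyl)oxy]propanamide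
Conditions: TMSCl, imidazole, CH2Cl2, 0 °C
Reagents that add atoms: chlorotrimethylsilane, C[Si](C)(C)Cl
Why: O-silylation of the secondary alcohol gives a silyl ether that serves as a latent, proton-free alkoxide for the next step.

Step 11
Reactants: 14 4-geranyl-5-methoxy-3-(methoxymethoxy)-2-(trimethylsilyl)phenyl trifluoromethanesulfonate and 18 (3S)-3-(3,4-dimethoxyphenyl)-N-methoxy-N-methyl-3-[(trimethylsilyl)oxy]propanamide
Product: 23 (2S)-2-(3,4-dimethoxyphenyl)-6-geranyl-7-methoxy-5-(methoxymethoxy)-2,3-dihydro-4H-chromen-4-one, via potassium alkoxide 19 (not isolated), via aryne 20 (not isolated), via arylpotassium 21 (not isolated), via tetrahedral adduct 22 (not isolated)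
Conditions: 18 (1.5 equiv), KF, 18-crown-6, THF, 0 °C; then 14 added slowly, 0 → 20 °C; AcOH quench at 0 °C
Reagents that add atoms: none
Why: Proposed new method: fluoride cleaves the O–Si bond of 18 to the proton-free alkoxide 19 and triggers 1,2-elimination of 14 to aryne 20; 19 adds to C8a, the aryne carbon remote from the C5 acetal oxygen, and the arylpotassium 21 formed at C4a attacks the tethered Weinreb amide in a 6-exo-trig acyl addition that forms the C4–C4a bond and closes ring C, the adduct 22 keeping the ketone masked until the acidic quench. The closest known reaction types are the fluoride-mediated annulation of arynes with salicylate esters to xanthones (phenoxide addition, then intramolecular acyl substitution by the aryl anion) and the O–H insertion of aliphatic alcohols into arynes; new here are the aliphatic alkoxide released from a silyl ether and the amide acceptor. No stereocentre is created: C2 comes from 18 and should keep its S configuration because its C–O bond is never broken, an amide enolate is too poor a leaving group for retro-aldol or E1cB loss of the oxygen, and 22 cannot undergo the base-induced opening to a chalcone that would racemise a free flavanone. The selectivity needed is regiochemical (oxygen at C8a and acyl at C4a, not the reverse) and is secured by the distortion that the C5 oxygen imposes on the aryne, as in 3-methoxy- and 3,5-dimethoxybenzyne; the silyl ether route leaves no O–H to protonate 21 before it cyclises. In one operation the step joins the two halves, makes both bonds from ring C to ring A and delivers the full ring-A substitution pattern.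

Step 12
Reactants: 23 (2S)-2-(3,4-dimethoxyphenyl)-6-geranyl-7-methoxy-5-(methoxymethoxy)-2,3-dihydro-4H-chromen-4-one
Product: 24 (2S)-2-(3,4-dimethoxyphenyl)-6-geranyl-5-hydroxy-7-methoxy-2,3-dihydro-4H-chromen-4-one (CNP0310479.1)
Conditions: HCl (0.5 M in MeOH), THF, 20 °C; NaHCO3 quench
Reagents that add atoms: none
Why: Acid-catalysed acetal exchange (MOM cleavage) of the aryl MOM ether peri to the carbonyl should proceed under conditions mild enough to leave the geranyl diene and the C2 stereocentre untouched, revealing the hydrogen-bonded 5-OH.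

**Compound list**

1 | 5-methoxybenzene-1,3-diol | COc1cc(O)cc(O)c1 | starting material
2 | 3-methoxy-5-{[tri(propan-2-yl)silyl]oxy}phenol | COc1cc(O)cc(O[Si](C(C)C)(C(C)C)C(C)C)c1 | intermediate
3 | [3-methoxy-5-(methoxymethoxy)phenoxy]tri(propan-2-yl)silane | COCOc1cc(O[Si](C(C)C)(C(C)C)C(C)C)cc(OC)c1 | intermediate
4 | geranyl bromide, (2E)-1-bromo-3,7-dimethylocta-2,6-diene | BrC/C=C(\C)CCC=C(C)C | starting material
5 | {2-methoxy-6-(methoxymethoxy)-4-[tri(propan-2-yl)silyloxy]phenyl}lithium | COCOc1cc(O[Si](C(C)C)(C(C)C)C(C)C)cc(OC)c1[Li] | intermediate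
6 | {4-[(2E)-3,7-dimethylocta-2,6-dien-1-yl]-3-methoxy-5-(methoxymethoxy)phenoxy}tri(propan-2-yl)silane | COCOc1cc(O[Si](C(C)C)(C(C)C)C(C)C)cc(OC)c1C/C=C(\C)CCC=C(C)C | intermediate
7 | 4-[(2E)-3,7-dimethylocta-2,6-dien-1-yl]-3-methoxy-5-(methoxymethoxy)phenol | COCOc1cc(O)cc(OC)c1C/C=C(\C)CCC=C(C)C | intermediate
8 | 4-[(2E)-3,7-dimethylocta-2,6-dien-1-yl]-3-methoxy-5-(methoxymethoxy)phenyl N-(propan-2-yl)carbamate | COCOc1cc(OC(=O)NC(C)C)cc(OC)c1C/C=C(\C)CCC=C(C)C | intermediate
9 | 4-[(2E)-3,7-dimethylocta-2,6-dien-1-yl]-3-methoxy-5-(methoxymethoxy)phenyl N-(propan-2-yl)-N-(trimethylsilyl)carbamate | COCOc1cc(OC(=O)N(C(C)C)[Si](C)(C)C)cc(OC)c1C/C=C(\C)CCC=C(C)C | intermediate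
10 | {3-[(2E)-3,7-dimethylocta-2,6-dien-1-yl]-4-methoxy-2-(methoxymethoxy)-6-{[(propan-2-yl)(trimethylsilyl)carbamoyl]oxy}phenyl}lithium | COCOc1c([Li])c(OC(=O)N(C(C)C)[Si](C)(C)C)cc(OC)c1C/C=C(\C)CCC=C(C)C | intermediate
11 | 4-[(2E)-3,7-dimethylocta-2,6-dien-1-yl]-5-methoxy-3-(methoxymethoxy)-2-(trimethylsilyl)phenyl N-(propan-2-yl)-N-(trimethylsilyl)carbamate | COCOc1c([Si](C)(C)C)c(OC(=O)N(C(C)C)[Si](C)(C)C)cc(OC)c1C/C=C(\C)CCC=C(C)C | intermediate
12 | 4-[(2E)-3,7-dimethylocta-2,6-dien-1-yl]-5-methoxy-3-(methoxymethoxy)-2-(trimethylsilyl)phenyl N-(propan-2-yl)carbamate | COCOc1c([Si](C)(C)C)c(OC(=O)NC(C)C)cc(OC)c1C/C=C(\C)CCC=C(C)C | intermediate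
13 | 4-[(2E)-3,7-dimethylocta-2,6-dien-1-yl]-5-methoxy-3-(methoxymethoxy)-2-(trimethylsilyl)phenol | COCOc1c([Si](C)(C)C)c(O)cc(OC)c1C/C=C(\C)CCC=C(C)C | intermediate
14 | 4-[(2E)-3,7-dimethylocta-2,6-dien-1-yl]-5-methoxy-3-(methoxymethoxy)-2-(trimethylsilyl)phenyl trifluoromethanesulfonate | COCOc1c([Si](C)(C)C)c(OS(=O)(=O)C(F)(F)F)cc(OC)c1C/C=C(\C)CCC=C(C)C | intermediate
15 | ethyl 3-(3,4-dimethoxyphenyl)-3-oxopropanoate | CCOC(=O)CC(=O)c1ccc(OC)c(OC)c1 | starting material
16 | ethyl (3S)-3-(3,4-dimethoxyphenyl)-3-hydroxypropanoate | CCOC(=O)C[C@H](O)c1ccc(OC)c(OC)c1 | intermediate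
17 | (3S)-3-(3,4-dimethoxyphenyl)-3-hydroxy-N-methoxy-N-methylpropanamide | CON(C)C(=O)C[C@H](O)c1ccc(OC)c(OC)c1 | intermediate
18 | (3S)-3-(3,4-dimethoxyphenyl)-N-methoxy-N-methyl-3-[(trimethylsilyl)oxy]propanamide | CON(C)C(=O)C[C@H](O[Si](C)(C)C)c1ccc(OC)c(OC)c1 | intermediate
19 | potassium (1S)-1-(3,4-dimethoxyphenyl)-3-[methoxy(methyl)amino]-3-oxopropan-1-olate | CON(C)C(=O)C[C@H]([O-])c1ccc(OC)c(OC)c1.[K+] | intermediate
20 | 4-[(2E)-3,7-dimethylocta-2,6-dien-1-yl]-5-methoxy-3-(methoxymethoxy)-1,2-didehydrobenzene (aryne, triple bond between the former C–OTf and C–Si carbons) | COCOC1=C(C/C=C(\C)CCC=C(C)C)C(OC)=CC#C1 | intermediate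
21 | [6-{[(1S)-1-(3,4-dimethoxyphenyl)-3-[methoxy(methyl)amino]-3-oxopropyl]oxy}-3-[(2E)-3,7-dimethylocta-2,6-dien-1-yl]-4-methoxy-2-(methoxymethoxy)phenyl]potassium | COCOc1c([K])c(O[C@@H](CC(=O)N(C)OC)c2ccc(OC)c(OC)c2)cc(OC)c1C/C=C(\C)CCC=C(C)C | intermediate
22 | potassium (2S)-2-(3,4-dimethoxyphenyl)-6-[(2E)-3,7-dimethylocta-2,6-dien-1-yl]-7-methoxy-4-[methoxy(methyl)amino]-5-(methoxymethoxy)-3,4-dihydro-2H-chromen-4-olate (C4 configuration undefined) | COc1ccc([C@@H]2CC([O-])(N(C)OC)c3c(cc(OC)c(C/C=C(\C)CCC=C(C)C)c3OCOC)O2)cc1OC.[K+] | intermediate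
23 | (2S)-2-(3,4-dimethoxyphenyl)-6-[(2E)-3,7-dimethylocta-2,6-dien-1-yl]-7-methoxy-5-(methoxymethoxy)-2,3-dihydro-4H-chromen-4-one | COc1ccc([C@@H]2CC(=O)c3c(cc(OC)c(C/C=C(\C)CCC=C(C)C)c3OCOC)O2)cc1OC | intermediate
24 | (2S)-2-(3,4-dimethoxyphenyl)-6-[(2E)-3,7-dimethylocta-2,6-dien-1-yl]-5-hydroxy-7-methoxy-2,3-dihydro-4H-chromen-4-one | COc1ccc([C@@H]2CC(=O)c3c(cc(OC)c(C/C=C(\C)CCC=C(C)C)c3O)O2)cc1OC | target

**Step count and risks**

Total steps: 12. Longest linear sequence: 9 (steps 1–7, 11, 12); steps 8–10 form the second branch.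

Steps most likely to fail:

1. Step 11 (proposed new method). What may go wrong: protonation of the aryl anion before it reaches the amide (for example by 1,5-proton transfer from C3), fragmentation of the alkoxide before it meets the aryne, or an ene reaction of the aryne with a geranyl double bond. The fallback uses known reactions and keeps the C4–C4a ring closure; it sets out from aryllithium 10 (generated from 8 as in step 6) and from 15, and comes back at 23. Quenching 10 with 1,2-diiodoethane should give the N-silyl iodo carbamate F1, hydrolysed on work-up to 4-geranyl-2-iodo-5-methoxy-3-(methoxymethoxy)phenyl N-(propan-2-yl)carbamate F2. Et2NH/DBU cleavage as in step 7 then gives 4-geranyl-2-iodo-5-methoxy-3-(methoxymethoxy)phenol F3. In parallel, 15 is reduced with the (R,R) catalyst to ethyl (3R)-3-(3,4-dimethoxyphenyl)-3-hydroxypropanoate F4 and converted as in step 9 into (3R)-3-(3,4-dimethoxyphenyl)-3-hydroxy-N-methoxy-N-methylpropanamide F5. Mitsunobu etherification of F3 with F5 (PPh3, DIAD, toluene, −20 °C) inverts the carbinol carbon and should give the (3S)-3-(2-iodoaryloxy) Weinreb amide F6. Iodine–magnesium exchange with i-PrMgCl·LiCl at −40 °C gives the arylmagnesium chloride F7, which closes ring C on the amide (Parham-type cyclisation) through the chelated magnesium hemiaminal F8; mild acidic work-up gives 23. The point to watch is partial ionisation of the electron-rich benzylic alcohol during the Mitsunobu step.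

2. Step 6. What may go wrong: metalation at the wrong site (the other ortho position or the benzylic–allylic CH2 of the geranyl chain), or loss of the MOM group to the silyl triflate. The fallback changes the directing group; it sets out from 6 and comes back at 13. In 6 the only free position ortho to the MOM acetal is the one required, so s-BuLi/TMEDA (THF, −78 °C) should give the aryllithium F9 and TMSCl the C-silylated TIPS ether F10. TBAF/AcOH then cleaves only the O–Si bond to give 13, which is triflated to 14 with PhNTf2/DBU as in the second half of step 7.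

3. Step 3. What may go wrong: slow or misdirected deprotonation of 3, or allylic transposition during the substitution. The fallback fixes the site by electrophilic substitution instead of deprotonation; it sets out from 3 and comes back at 5. NBS (1 equiv, CH2Cl2, −40 °C) should brominate the position between OMOM and OMe, the other two being shielded by OTIPS, to give the aryl bromide F11. Bromine–lithium exchange with n-BuLi at −78 °C then gives 5, which is geranylated to 6 as in step 3.

**Further compounds**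

F1 | step 11 | 4-[(2E)-3,7-dimethylocta-2,6-dien-1-yl]-2-iodo-5-methoxy-3-(methoxymethoxy)phenyl N-(propan-2-yl)-N-(trimethylsilyl)carbamate | COCOc1c(I)c(OC(=O)N(C(C)C)[Si](C)(C)C)cc(OC)c1C/C=C(\C)CCC=C(C)C
F2 | step 11 | 4-[(2E)-3,7-dimethylocta-2,6-dien-1-yl]-2-iodo-5-methoxy-3-(methoxymethoxy)phenyl N-(propan-2-yl)carbamate | COCOc1c(I)c(OC(=O)NC(C)C)cc(OC)c1C/C=C(\C)CCC=C(C)C
F3 | step 11 | 4-[(2E)-3,7-dimethylocta-2,6-dien-1-yl]-2-iodo-5-methoxy-3-(methoxymethoxy)phenol | COCOc1c(I)c(O)cc(OC)c1C/C=C(\C)CCC=C(C)C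
F4 | step 11 | ethyl (3R)-3-(3,4-dimethoxyphenyl)-3-hydroxypropanoate | CCOC(=O)C[C@@H](O)c1ccc(OC)c(OC)c1
F5 | step 11 | (3R)-3-(3,4-dimethoxyphenyl)-3-hydroxy-N-methoxy-N-methylpropanamide | CON(C)C(=O)C[C@@H](O)c1ccc(OC)c(OC)c1
F6 | step 11 | (3S)-3-(3,4-dimethoxyphenyl)-3-{4-[(2E)-3,7-dimethylocta-2,6-dien-1-yl]-2-iodo-5-methoxy-3-(methoxymethoxy)phenoxy}-N-methoxy-N-methylpropanamide | COCOc1c(I)c(O[C@@H](CC(=O)N(C)OC)c2ccc(OC)c(OC)c2)cc(OC)c1C/C=C(\C)CCC=C(C)C
F7 | step 11 | chloro[6-{[(1S)-1-(3,4-dimethoxyphenyl)-3-[methoxy(methyl)amino]-3-oxopropyl]oxy}-3-[(2E)-3,7-dimethylocta-2,6-dien-1-yl]-4-methoxy-2-(methoxymethoxy)phenyl]magnesium | COCOc1c([Mg]Cl)c(O[C@@H](CC(=O)N(C)OC)c2ccc(OC)c(OC)c2)cc(OC)c1C/C=C(\C)CCC=C(C)C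
F8 | step 11 | chloromagnesium (2S)-2-(3,4-dimethoxyphenyl)-6-[(2E)-3,7-dimethylocta-2,6-dien-1-yl]-7-methoxy-4-[methoxy(methyl)amino]-5-(methoxymethoxy)-3,4-dihydro-2H-chromen-4-olate | COc1ccc([C@@H]2CC(O[Mg]Cl)(N(C)OC)c3c(cc(OC)c(C/C=C(\C)CCC=C(C)C)c3OCOC)O2)cc1OC
F9 | step 6 | {3-[(2E)-3,7-dimethylocta-2,6-dien-1-yl]-4-methoxy-2-(methoxymethoxy)-6-[tri(propan-2-yl)silyloxy]phenyl}lithium | COCOc1c([Li])c(O[Si](C(C)C)(C(C)C)C(C)C)cc(OC)c1C/C=C(\C)CCC=C(C)C
F10 | step 6 | {4-[(2E)-3,7-dimethylocta-2,6-dien-1-yl]-5-methoxy-3-(methoxymethoxy)-2-(trimethylsilyl)phenoxy}tri(propan-2-yl)silane | COCOc1c([Si](C)(C)C)c(O[Si](C(C)C)(C(C)C)C(C)C)cc(OC)c1C/C=C(\C)CCC=C(C)C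
F11 | step 3 | [4-bromo-3-methoxy-5-(methoxymethoxy)phenoxy]tri(propan-2-yl)silane | COCOc1cc(O[Si](C(C)C)(C(C)C)C(C)C)cc(OC)c1Br
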